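Late in the teal run, which is the flask asked about followed so far, the readings of monomer in chains seemed to level, and that late level with the time taken to reach it was what I wanted.

| flask | free monomer | initiator | temperature | remark | time |
|---|---|---|---|---|---|
| teal | 0.25 M | 1.2 mM | 70 °C | the very flask that is asked about, followed so far |  |
| green | 0.25 M | 1.2 mM | 65 °C | run made earlier |  |
| flask | 0.25 M | 1.2 mM | 70 °C |  | 12 h |

| run | time / h | monomer in chains / % | free monomer / % |
|---|---|---|---|
| teal | 2.00 | 55 | 3 |
| teal | 4.00 | 52 | 1 |
| teal | 6.00 | 43 | 2 |
| teal | 8.00 | 45 | 0 |
| teal | 10.0 | 43 | 0 |
| green | 2.00 | 63 | 3 |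
| green | 4.00 | 57 | 1 |
| green | 6.00 | 51 | 0 |
| green | 8.00 | 48 | 2 |
| green | 10.0 | 43 | 0 |

(readings scatter by 1.5 percentage points)

- dusk: at 12 h take out 90 % of the monomer in chains then present, then wait 4.0 h
- autumn: at 12 h raise the temperature by 20 K, then wait 4.0 h
- dawn: change nothing and wait 4.0 h more
- noon: at 12 h add initiator, 50.0 % of the amount charged, then wait 4.0 h

- in percentages every species weighs as the free monomer in it: one side product counts as two
- what is taken out of monomer in chains is counted as made
- on the list of suspects stand: free monomer + initiator -> living end + monomer in chains; free monomer + living end -> monomer in chains + living end; living end + free monomer -> dead end; free monomer + monomer in chains -> side product; monomer in chains + initiator <-> isomer of the product + initiator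
- additions bring no volume worth counting

- monomer in chains, in percent of the free monomer first charged, at 12 h
- which option adds most monomer in chains ("none" when 2 percentage points or less is all one gets) (dusk / autumn / dawn / noon / none)
- monomer in chains present, with what was taken out counted in, in percent of the free monomer first charged, after dawn
- monomer in chains present, with what was taken out counted in, in percent of the free monomer first charged, after noon

1. From 2.00 h on, free monomer read 3 % or less, well below the 55 % in chains. I therefore watched the fall of the chains. My first level L, the mean of the last 3 teal readings, was 43.7 %.

2. I treated the gap above L as pseudo-first-order, losing the same share in equal times. Its first two values gave a half-life of 4.51 h. But a reading scatters by 1.5 percentage points, and those two readings differ by 3 points. So I averaged the readings at 4.00 h and 6.00 h, and this gave 1.92 h.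

3. The objection was that with such a half-life those last readings had not come to rest: their mean still held 13.5 % of the gap from 2.00 h. Taking that out lowered L to 41.9 %.

4. Repeating step 2 with this L gave the gap half-life H, the time in which the distance of monomer in chains from its late level halves, of 2.45 h.

5. Counting 4.08 half-lives from 2.00 h to 12 h, I expected 42.7 % in the flask. The green run gave me no level for reckoning the effect of heat.

The forecast, a little lower than mine, said 42 % (38 % to 45 %), with 41 % after dawn and 40.5 % after noon, and it chose dusk. It assumed a “relaxation rate of about 0.3 per hour”.

The flask stood at 41.9 % at 12 h, and autumn added most, 13 points against 9.3 points for dusk. After noon the flask stood at 40.5 %. The neighbour run at 85 °C held 11.8 % isomer of the product, against 28.1 % in this flask.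

    free monomer + initiator → living end + monomer in chains (k = 0.132 /M/min, Ea = 73.0 kJ/mol)
    free monomer + living end → monomer in chains + living end, rate k2*[living end]*[free monomer] (k = 99.7 /M/min, Ea = 47.0 kJ/mol)
    living end + free monomer → dead end (k = 0.322 /M/min, Ea = 82.0 kJ/mol)
    free monomer + monomer in chains → side product (k = 0.0477 /M/min, Ea = 84.0 kJ/mol)
    monomer in chains + initiator ⇌ isomer of the product + initiator, rate k5*[initiator]*[monomer in chains] forward; the back reaction follows from the equilibrium constant (K = 0.731, k = 5.52 /M/min, Ea = 46.0 kJ/mol, ΔH = −52.0 kJ/mol)
    (constants at 70 °C)

Over the 4.0 h of dawn, H shrinks this flask's gap above the 40.4 % of 120 h to a predicted 40.9 %; the flask gave 40.9 %. The same charge read at 3.0 h stood at 54.4 %, and H carries that reading to 41.5 % at 12 h, where the flask stood at 41.9 %.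

(The numbers in the tables come from a simulation for an exercise, noise included.)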